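**Retrosynthetic overview**
1. Target 30 comes from its bis-silyl ether 29, which is disconnected at the C5–O ester bond into hydroxy lactone 23 and dienoic acid 28.
2. The only ring, the dihydropyranone, is made last in the chain series: furyl carbinol 20 is ring-expanded (furan to pyranone, Achmatowicz) to lactol 21, which is isomerised to 23.
3. 20 comes from carbamate 13 and furyl boronate 14 (C5–C6 bond). 13 is grown from bromo alcohol 1 by three successive 1,2-boronate shifts that add C9, C10 and C11.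
4. 28 comes from silyloxybutanal 24 by organocatalytic α-hydroxymethylation (C6' stereocentre) and two olefinations.

Assumption: 14 and 24 are bought in their protected forms (pinacol boronate, TBS ether); ethyl 2,4,6-triisopropylbenzoate, 2-(triphenylphosphoranylidene)propanal and diethylphosphonoacetic acid are bought reagents.

Atom labels C5–C11 refer to the lactone numbering of the target (C6 ring carbon bearing the side chain, C7 and C9 methyl-bearing, C11 carbinol); primed labels refer to the acyl chain.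

**Step 1**
Reactants: 1 (R)-3-bromo-2-methylpropan-1-ol
Product: 2 (R)-3-bromo-2-methylpropyl N,N-diisopropylcarbamate
Conditions: iPr2NCOCl, Et3N, DMAP (cat.), CH2Cl2, reflux
Reagents that add atoms: N,N-diisopropylcarbamoyl chloride, CC(C)N(C(C)C)C(=O)Cl
Why: O-carbamoylation of the primary alcohol installs the Hoppe carbamate that protects C6–O now and directs the lithiation at C6 in step 7; the stereocentre of 1 (future C7) is not touched.

**Step 2**
Reactants: 2 (R)-3-bromo-2-methylpropyl N,N-diisopropylcarbamate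
Product: 3 (S)-2-methyl-3-(4,4,5,5-tetramethyl-1,3,2-dioxaborolan-2-yl)propyl N,N-diisopropylcarbamate
Conditions: B2pin2, CuI (10 mol %), PPh3 (13 mol %), LiOMe, DMF, 25 °C
Reagents that add atoms: bis(pinacolato)diboron, CC1(C)OB(OC1(C)C)B1OC(C)(C)C(C)(C)O1
Why: Copper-catalysed borylation of a primary alkyl bromide replaces Br by Bpin at C8 without affecting the adjacent stereocentre or the carbamate.

**Step 3**
Reactants: 3 (S)-2-methyl-3-(4,4,5,5-tetramethyl-1,3,2-dioxaborolan-2-yl)propyl N,N-diisopropylcarbamate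
Product: 5 (2S,4R)-2-methyl-4-(4,4,5,5-tetramethyl-1,3,2-dioxaborolan-2-yl)pentyl N,N-diisopropylcarbamate, via boronate complex 4 (not isolated)
Conditions: ethyl 2,4,6-triisopropylbenzoate, sBuLi, (−)-sparteine, Et2O, −78 °C, 5 h; then 3, −78 °C, 1 h; then reflux, 16 h
Reagents that add atoms: ethyl 2,4,6-triisopropylbenzoate, CCOC(=O)c1c(C(C)C)cc(C(C)C)cc1C(C)C
Why: Hoppe–Aggarwal lithiation–borylation, in which the (S)-configured lithiated benzoate (pro-S proton removed under sparteine control) adds to boron with retention and the C8 group then undergoes a stereospecific 1,2-metallate shift with inversion, setting C9 under reagent control 1,3-syn to C7.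

**Step 4**
Reactants: 5 (2S,4R)-2-methyl-4-(4,4,5,5-tetramethyl-1,3,2-dioxaborolan-2-yl)pentyl N,N-diisopropylcarbamate
Product: 7 (2S,4S)-2,4-dimethyl-5-(4,4,5,5-tetramethyl-1,3,2-dioxaborolan-2-yl)pentyl N,N-diisopropylcarbamate, via boronate complex 6 (not isolated)
Conditions: BrCH2Cl, nBuLi, Et2O, −78 → 25 °C
Reagents that add atoms: bromochloromethane, ClCBr
Why: Matteson homologation, in which chloromethyllithium forms the ate complex and the secondary carbon migrates from boron to carbon with retention, inserting C10 without changing C9.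

**Step 5**
Reactants: 8 (S)-but-3-en-2-ol
Product: 9 (S)-but-3-en-2-yl N,N-diisopropylcarbamate
Conditions: NaH, THF, 0 °C; then iPr2NCOCl, reflux
Reagents that add atoms: N,N-diisopropylcarbamoyl chloride, CC(C)N(C(C)C)C(=O)Cl
Why: O-carbamoylation of the sodium alkoxide, with no bond to the stereocentre broken.

**Step 6**
Reactants: 7 (2S,4S)-2,4-dimethyl-5-(4,4,5,5-tetramethyl-1,3,2-dioxaborolan-2-yl)pentyl N,N-diisopropylcarbamate; 9 (S)-but-3-en-2-yl N,N-diisopropylcarbamate
Product: 13 (2S,4R,6R)-6-hydroxy-2,4,6-trimethyloct-7-en-1-yl N,N-diisopropylcarbamate, via lithiated carbamate 10 (not isolated), via boronate complex 11 (not isolated), via tertiary boronic ester 12 (not isolated)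
Conditions: 9, sBuLi, TMEDA, Et2O, −78 °C, 20 min; then 7, −78 °C, 1 h; MgBr2·OEt2, MeOH, −78 → 25 °C; then NaOH (2 M), H2O2 (30%), THF, 0 → 25 °C
Reagents that add atoms: hydrogen peroxide, OO
Why: Lithiation–borylation of a secondary allylic carbamate (α-deprotonation with retention, α-borylation with retention, 1,2-metallate shift of C10 with inversion) forms C10–C11 and converts the (S)-carbinol centre of 9 into the tertiary boronate, whose stereoretentive oxidation gives the (R)-tertiary allylic alcohol.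

**Step 7**
Reactants: 13 (2S,4R,6R)-6-hydroxy-2,4,6-trimethyloct-7-en-1-yl N,N-diisopropylcarbamate; 14 2-(furan-2-yl)-4,4,5,5-tetramethyl-1,3,2-dioxaborolane
Product: 20 (1R,2S,4R,6R)-1-(furan-2-yl)-2,4,6-trimethyloct-7-ene-1,6-diol, via silyl ether 15 (not isolated), via lithiated carbamate 16 (not isolated), via boronate complex 17 (not isolated), via furyl boronic ester 18 (not isolated), via silylated carbinol 19 (not isolated)
Conditions: nBuLi (1 equiv), Et2O, −78 °C, then TMSCl, 0 °C; (−)-sparteine, sBuLi, −78 °C, 5 h; 14, −78 °C, 1 h; MgBr2·OEt2, reflux, 12 h; then NaOH (2 M), H2O2 (30%), THF/MeOH, 0 → 25 °C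
Reagents that add atoms: hydrogen peroxide, OO
Why: Sparteine-directed Hoppe lithiation removes the pro-S proton at C6, borylation with 14 and 1,2-migration of the furyl group from boron to carbon (inversion) form the C5–C6 bond, and stereoretentive C–B oxidation gives the (R)-furyl carbinol, 6,7-syn, under reagent control; the tertiary OH is masked in the flask as its TMS ether and freed again in the basic oxidative work-up.

**Step 8**
Reactants: 20 (1R,2S,4R,6R)-1-(furan-2-yl)-2,4,6-trimethyloct-7-ene-1,6-diol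
Product: 21 (2R)-6-hydroxy-2-[(2S,4R,6R)-6-hydroxy-4,6-dimethyloct-7-en-2-yl]-2H-pyran-3(6H)-one (both anomers)
Conditions: NBS, NaHCO3, NaOAc, THF/H2O (4:1), 0 °C
Reagents that add atoms: water, O
Why: Achmatowicz rearrangement (bromonium attack at furan C5, water addition, opening to the cis-enedione and reclosure through the carbinol oxygen) expands the furan to the six-membered pyranone by an ionic pathway, leaving C6 unchanged and the far less electron-rich vinyl group untouched.

**Step 9**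
Reactants: 21 (2R)-6-hydroxy-2-[(2S,4R,6R)-6-hydroxy-4,6-dimethyloct-7-en-2-yl]-2H-pyran-3(6H)-one
Product: 23 (5R,6R)-5-hydroxy-6-[(2S,4R,6R)-6-hydroxy-4,6-dimethyloct-7-en-2-yl]-5,6-dihydro-2H-pyran-2-one, via ketolactone 22 (not isolated)
Conditions: Ru(p-cymene)[(S,S)-TsNCHPhCHPhNH] (2 mol %, preformed amido complex), CH2Cl2, 25 °C, no added oxidant or reductant
Reagents that add atoms: none
Why: Proposed new method: the 16-electron Ru amide dehydrogenates the lactol O–H/C–H to the lactone and the resulting Ru–H/N–H pair returns the hydrogen to the C5 ketone in a 1,2-sense (outer-sphere, C=O preferred over C=C), so 21 isomerises through ketolactone 22 to 23, driven by lactone formation; hydride arrives anti to the C6 side chain (substrate bias, expected to be reinforced by the (S,S)-ligand by analogy with aryl and alkynyl ketone reductions), giving the 5,6-cis (5R) alcohol; the closest known reaction types are Noyori–Ikariya transfer hydrogenation, Ru-catalysed lactol-to-lactone dehydrogenation and iridium-catalysed internal redox isomerisation of Achmatowicz lactols.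

**Step 10**
Reactants: 24 4-((tert-butyldimethylsilyl)oxy)butanal
Product: 26 (S,E)-6-((tert-butyldimethylsilyl)oxy)-4-(hydroxymethyl)-2-methylhex-2-enal, via hydroxymethyl aldehyde 25 (not isolated)
Conditions: aq. CH2O, (S)-α,α-diphenylprolinol TMS ether (20 mol %), pH 7 phosphate buffer, toluene, 25 °C; then Ph3P=C(Me)CHO (3 equiv), 45 °C
Reagents that add atoms: formaldehyde, C=O; 2-(triphenylphosphoranylidene)propanal, CC(C=O)=P(c1ccccc1)(c1ccccc1)c1ccccc1
Why: Enamine catalysis, in which the (S)-prolinol silyl ether shields one enamine face so formaldehyde adds from the open face to give (R)-25 (the future 6'S centre), and the stabilised Wittig ylide then traps the labile aldehyde in the same flask as the (E)-trisubstituted enal.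

**Step 11**
Reactants: 26 (S,E)-6-((tert-butyldimethylsilyl)oxy)-4-(hydroxymethyl)-2-methylhex-2-enal
Product: 27 (S,E)-6-((tert-butyldimethylsilyl)oxy)-4-(((tert-butyldimethylsilyl)oxy)methyl)-2-methylhex-2-enal
Conditions: TBSCl, imidazole, DMF, 25 °C
Reagents that add atoms: tert-butyldimethylsilyl chloride, CC(C)(C)[Si](C)(C)Cl
Why: Silylation of the primary alcohol under mild conditions that leave the enal and its γ-stereocentre untouched.

**Step 12**
Reactants: 27 (S,E)-6-((tert-butyldimethylsilyl)oxy)-4-(((tert-butyldimethylsilyl)oxy)methyl)-2-methylhex-2-enal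
Product: 28 (2E,4E,6S)-8-((tert-butyldimethylsilyl)oxy)-6-(((tert-butyldimethylsilyl)oxy)methyl)-4-methylocta-2,4-dienoic acid
Conditions: (EtO)2P(O)CH2CO2H, Zn(OTf)2, TMEDA, DBU, THF, 25 °C
Reagents that add atoms: diethylphosphonoacetic acid, CCOP(=O)(CC(=O)O)OCC
Why: Zinc-promoted Horner–Wadsworth–Emmons olefination with the free phosphonoacetic acid gives the (2E)-dienoic acid directly under amine bases too weak to deprotonate the γ-position of the enal.

**Step 13**
Reactants: 23 (5R,6R)-5-hydroxy-6-[(2S,4R,6R)-6-hydroxy-4,6-dimethyloct-7-en-2-yl]-5,6-dihydro-2H-pyran-2-one; 28 (2E,4E,6S)-8-((tert-butyldimethylsilyl)oxy)-6-(((tert-butyldimethylsilyl)oxy)methyl)-4-methylocta-2,4-dienoic acid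
Product: 29 (5R,6R)-6-[(2S,4R,6R)-6-hydroxy-4,6-dimethyloct-7-en-2-yl]-2-oxo-5,6-dihydro-2H-pyran-5-yl (2E,4E,6S)-8-((tert-butyldimethylsilyl)oxy)-6-(((tert-butyldimethylsilyl)oxy)methyl)-4-methylocta-2,4-dienoate
Conditions: DCC, DMAP (10 mol %), CH2Cl2, 0 → 25 °C
Reagents that add atoms: none
Why: Steglich esterification acylates the secondary allylic C5–OH with retention (the C5–O bond is not broken), while the hindered tertiary alcohol does not react and the low DMAP loading avoids base-induced translactonisation.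

**Step 14**
Reactants: 29 (5R,6R)-6-[(2S,4R,6R)-6-hydroxy-4,6-dimethyloct-7-en-2-yl]-2-oxo-5,6-dihydro-2H-pyran-5-yl (2E,4E,6S)-8-((tert-butyldimethylsilyl)oxy)-6-(((tert-butyldimethylsilyl)oxy)methyl)-4-methylocta-2,4-dienoate
Product: 30 (5R,6R)-6-[(2S,4R,6R)-6-hydroxy-4,6-dimethyloct-7-en-2-yl]-2-oxo-5,6-dihydro-2H-pyran-5-yl (2E,4E,6S)-8-hydroxy-6-(hydroxymethyl)-4-methylocta-2,4-dienoate
Conditions: HF·pyridine, pyridine, THF, 0 → 25 °C
Reagents that add atoms: none
Why: Buffered fluoride desilylation removes both primary TBS ethers without harming the unsaturated lactone, the dienoate ester or the tertiary allylic alcohol.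

**Compound list**
1 | (R)-3-bromo-2-methylpropan-1-ol | BrC[C@H](C)CO | starting material
2 | (R)-3-bromo-2-methylpropyl N,N-diisopropylcarbamate | BrC[C@H](C)COC(=O)N(C(C)C)C(C)C | intermediate
3 | (S)-2-methyl-3-(4,4,5,5-tetramethyl-1,3,2-dioxaborolan-2-yl)propyl N,N-diisopropylcarbamate | CC1(C)OB(OC1(C)C)C[C@H](C)COC(=O)N(C(C)C)C(C)C | intermediate
4 | lithium boronate complex of 3 carrying the (S)-1-(2,4,6-triisopropylbenzoyloxy)ethyl group on boron | [Li+].C[C@@H](OC(=O)c1c(C(C)C)cc(C(C)C)cc1C(C)C)[B-]1(OC(C)(C)C(C)(C)O1)C[C@H](C)COC(=O)N(C(C)C)C(C)C | intermediate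
5 | (2S,4R)-2-methyl-4-(4,4,5,5-tetramethyl-1,3,2-dioxaborolan-2-yl)pentyl N,N-diisopropylcarbamate | CC1(C)OB(OC1(C)C)[C@H](C)C[C@H](C)COC(=O)N(C(C)C)C(C)C | intermediate
6 | lithium chloromethyl boronate complex of 5 | [Li+].ClC[B-]1(OC(C)(C)C(C)(C)O1)[C@H](C)C[C@H](C)COC(=O)N(C(C)C)C(C)C | intermediate
7 | (2S,4S)-2,4-dimethyl-5-(4,4,5,5-tetramethyl-1,3,2-dioxaborolan-2-yl)pentyl N,N-diisopropylcarbamate | CC1(C)OB(OC1(C)C)C[C@H](C)C[C@H](C)COC(=O)N(C(C)C)C(C)C | intermediate
8 | (S)-but-3-en-2-ol | C=C[C@H](C)O | starting material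
9 | (S)-but-3-en-2-yl N,N-diisopropylcarbamate | C=C[C@H](C)OC(=O)N(C(C)C)C(C)C | intermediate
10 | (S)-2-lithiobut-3-en-2-yl N,N-diisopropylcarbamate | C=C[C@]([Li])(C)OC(=O)N(C(C)C)C(C)C | intermediate
11 | lithium boronate complex of 7 carrying the 2-(diisopropylcarbamoyloxy)but-3-en-2-yl group on boron | [Li+].C=C[C@](C)(OC(=O)N(C(C)C)C(C)C)[B-]1(OC(C)(C)C(C)(C)O1)C[C@H](C)C[C@H](C)COC(=O)N(C(C)C)C(C)C | intermediate
12 | (2S,4R,6S)-2,4,6-trimethyl-6-(4,4,5,5-tetramethyl-1,3,2-dioxaborolan-2-yl)oct-7-en-1-yl N,N-diisopropylcarbamate | C=C[C@](C)(B1OC(C)(C)C(C)(C)O1)C[C@H](C)C[C@H](C)COC(=O)N(C(C)C)C(C)C | intermediate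
13 | (2S,4R,6R)-6-hydroxy-2,4,6-trimethyloct-7-en-1-yl N,N-diisopropylcarbamate | C=C[C@](C)(O)C[C@H](C)C[C@H](C)COC(=O)N(C(C)C)C(C)C | intermediate
14 | 2-(furan-2-yl)-4,4,5,5-tetramethyl-1,3,2-dioxaborolane | CC1(C)OB(OC1(C)C)c1ccco1 | starting material
15 | (2S,4R,6R)-2,4,6-trimethyl-6-(trimethylsilyloxy)oct-7-en-1-yl N,N-diisopropylcarbamate | C=C[C@](C)(O[Si](C)(C)C)C[C@H](C)C[C@H](C)COC(=O)N(C(C)C)C(C)C | intermediate
16 | (1S)-1-lithio derivative of 15 | C=C[C@](C)(O[Si](C)(C)C)C[C@H](C)C[C@H](C)[C@H]([Li])OC(=O)N(C(C)C)C(C)C | intermediate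
17 | lithium boronate complex of 14 carrying the carbamoyloxyalkyl group of 16 on boron | [Li+].C=C[C@](C)(O[Si](C)(C)C)C[C@H](C)C[C@H](C)[C@@H](OC(=O)N(C(C)C)C(C)C)[B-]1(OC(C)(C)C(C)(C)O1)c1ccco1 | intermediate
18 | trimethylsilyl ether of (3R,5R,7S,8R)-8-(furan-2-yl)-3,5,7-trimethyl-8-(4,4,5,5-tetramethyl-1,3,2-dioxaborolan-2-yl)oct-1-en-3-ol | C=C[C@](C)(O[Si](C)(C)C)C[C@H](C)C[C@H](C)[C@@H](B1OC(C)(C)C(C)(C)O1)c1ccco1 | intermediate
19 | (1R,2S,4R,6R)-1-(furan-2-yl)-2,4,6-trimethyl-6-(trimethylsilyloxy)oct-7-en-1-ol | C=C[C@](C)(O[Si](C)(C)C)C[C@H](C)C[C@H](C)[C@@H](O)c1ccco1 | intermediate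
20 | (1R,2S,4R,6R)-1-(furan-2-yl)-2,4,6-trimethyloct-7-ene-1,6-diol | C=C[C@](C)(O)C[C@H](C)C[C@H](C)[C@@H](O)c1ccco1 | intermediate
21 | (2R)-6-hydroxy-2-[(2S,4R,6R)-6-hydroxy-4,6-dimethyloct-7-en-2-yl]-2H-pyran-3(6H)-one (both anomers) | C=C[C@](C)(O)C[C@H](C)C[C@H](C)[C@H]1OC(O)C=CC1=O | intermediate
22 | (6R)-6-[(2S,4R,6R)-6-hydroxy-4,6-dimethyloct-7-en-2-yl]-2H-pyran-2,5(6H)-dione | C=C[C@](C)(O)C[C@H](C)C[C@H](C)[C@H]1OC(=O)C=CC1=O | intermediate
23 | (5R,6R)-5-hydroxy-6-[(2S,4R,6R)-6-hydroxy-4,6-dimethyloct-7-en-2-yl]-5,6-dihydro-2H-pyran-2-one | C=C[C@](C)(O)C[C@H](C)C[C@H](C)[C@H]1OC(=O)C=C[C@H]1O | intermediate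
24 | 4-((tert-butyldimethylsilyl)oxy)butanal | O=CCCCO[Si](C)(C)C(C)(C)C | starting material
25 | (R)-4-((tert-butyldimethylsilyl)oxy)-2-(hydroxymethyl)butanal | O=C[C@@H](CO)CCO[Si](C)(C)C(C)(C)C | intermediate
26 | (S,E)-6-((tert-butyldimethylsilyl)oxy)-4-(hydroxymethyl)-2-methylhex-2-enal | O=C/C(C)=C/[C@@H](CO)CCO[Si](C)(C)C(C)(C)C | intermediate
27 | (S,E)-6-((tert-butyldimethylsilyl)oxy)-4-(((tert-butyldimethylsilyl)oxy)methyl)-2-methylhex-2-enal | O=C/C(C)=C/[C@@H](CO[Si](C)(C)C(C)(C)C)CCO[Si](C)(C)C(C)(C)C | intermediate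
28 | (2E,4E,6S)-8-((tert-butyldimethylsilyl)oxy)-6-(((tert-butyldimethylsilyl)oxy)methyl)-4-methylocta-2,4-dienoic acid | OC(=O)/C=C/C(C)=C/[C@@H](CO[Si](C)(C)C(C)(C)C)CCO[Si](C)(C)C(C)(C)C | intermediate
29 | bis-TBS ether of 30 (both primary hydroxyls silylated) | C=C[C@](C)(O)C[C@H](C)C[C@H](C)[C@H]1OC(=O)C=C[C@H]1OC(=O)/C=C/C(C)=C/[C@@H](CO[Si](C)(C)C(C)(C)C)CCO[Si](C)(C)C(C)(C)C | intermediate
30 | (5R,6R)-6-[(2S,4R,6R)-6-hydroxy-4,6-dimethyloct-7-en-2-yl]-2-oxo-5,6-dihydro-2H-pyran-5-yl (2E,4E,6S)-8-hydroxy-6-(hydroxymethyl)-4-methylocta-2,4-dienoate | C=C[C@](C)(O)C[C@H](C)C[C@H](C)[C@H]1OC(=O)C=C[C@H]1OC(=O)/C=C/C(C)=C/[C@@H](CO)CCO | target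

**Totals**
Total step count: 14.
Longest linear sequence: 10 steps (1, 2, 3, 4, 6, 7, 8, 9, 13, 14).

**Three steps most likely to fail**

Step 9 (the proposed new isomerisation). Conjugate reduction of the enedione or a poor cis/trans ratio could spoil it. The fallback sets out from 21: Dess–Martin periodinane (NaHCO3, CH2Cl2, 0 °C) oxidises the lactol to ketolactone 22, which is now isolated (no compound outside the list, entry F0). Luche reduction (NaBH4, CeCl3·7H2O, MeOH/CH2Cl2, −78 °C) then delivers hydride anti to the C6 side chain and comes back to the route at 23. Both operations are known chemistry on Achmatowicz-derived lactones.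

Step 6. The lithiated carbamate 10 has an unsubstituted γ-terminus, so γ-borylation or loss of configuration may compete with the wanted α-borylation. The fallback sets out from 7. A B-alkyl Suzuki–Miyaura coupling with (E)-3-iodobut-2-en-1-ol (Pd(dppf)Cl2, Ag2O, K2CO3, THF, 70 °C) gives (2S,4R,6E)-8-hydroxy-2,4,6-trimethyloct-6-en-1-yl N,N-diisopropylcarbamate F1. Sharpless epoxidation (Ti(OiPr)4, D-(−)-diethyl tartrate, tBuOOH, 4 Å sieves, CH2Cl2, −20 °C) gives (2S,4R)-5-[(2R,3R)-3-(hydroxymethyl)-2-methyloxiran-2-yl]-2,4-dimethylpentyl N,N-diisopropylcarbamate F2. Iodination (I2, PPh3, imidazole, CH2Cl2) gives (2S,4R)-5-[(2R,3S)-3-(iodomethyl)-2-methyloxiran-2-yl]-2,4-dimethylpentyl N,N-diisopropylcarbamate F3. Zinc dust (EtOH, reflux) opens the iodo epoxide reductively to the tertiary allylic alcohol, coming back at 13.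

Step 10. The hydroxymethyl aldehyde 25 can dehydrate or racemise before the slow formyl-stabilised ylide traps it. The fallback sets out from 24. The same hydroxymethylation followed by NaBH4 in the flask gives achiral 2-[2-((tert-butyldimethylsilyl)oxy)ethyl]propane-1,3-diol F4. Lipase-catalysed monoacetylation (vinyl acetate, with a Pseudomonas or porcine pancreatic lipase chosen to give the (R)-ester) gives (R)-4-((tert-butyldimethylsilyl)oxy)-2-(hydroxymethyl)butyl acetate F5. TBSCl/imidazole gives (S)-4-((tert-butyldimethylsilyl)oxy)-2-(((tert-butyldimethylsilyl)oxy)methyl)butyl acetate F6. K2CO3/MeOH gives (S)-4-((tert-butyldimethylsilyl)oxy)-2-(((tert-butyldimethylsilyl)oxy)methyl)butan-1-ol F7. Dess–Martin oxidation gives (R)-4-((tert-butyldimethylsilyl)oxy)-2-(((tert-butyldimethylsilyl)oxy)methyl)butanal F8. Wittig olefination with Ph3P=C(Me)CHO (toluene, 80 °C) comes back to the route at 27.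

**Further compounds**
F0 | step 9 | none | none
F1 | step 6 | (2S,4R,6E)-8-hydroxy-2,4,6-trimethyloct-6-en-1-yl N,N-diisopropylcarbamate | OC/C=C(C)/C[C@H](C)C[C@H](C)COC(=O)N(C(C)C)C(C)C
F2 | step 6 | (2S,4R)-5-[(2R,3R)-3-(hydroxymethyl)-2-methyloxiran-2-yl]-2,4-dimethylpentyl N,N-diisopropylcarbamate | OC[C@H]1O[C@]1(C)C[C@H](C)C[C@H](C)COC(=O)N(C(C)C)C(C)C
F3 | step 6 | (2S,4R)-5-[(2R,3S)-3-(iodomethyl)-2-methyloxiran-2-yl]-2,4-dimethylpentyl N,N-diisopropylcarbamate | IC[C@H]1O[C@]1(C)C[C@H](C)C[C@H](C)COC(=O)N(C(C)C)C(C)C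
F4 | step 10 | 2-[2-((tert-butyldimethylsilyl)oxy)ethyl]propane-1,3-diol | OCC(CO)CCO[Si](C)(C)C(C)(C)C
F5 | step 10 | (R)-4-((tert-butyldimethylsilyl)oxy)-2-(hydroxymethyl)butyl acetate | CC(=O)OC[C@@H](CO)CCO[Si](C)(C)C(C)(C)C
F6 | step 10 | (S)-4-((tert-butyldimethylsilyl)oxy)-2-(((tert-butyldimethylsilyl)oxy)methyl)butyl acetate | CC(=O)OC[C@@H](CO[Si](C)(C)C(C)(C)C)CCO[Si](C)(C)C(C)(C)C
F7 | step 10 | (S)-4-((tert-butyldimethylsilyl)oxy)-2-(((tert-butyldimethylsilyl)oxy)methyl)butan-1-ol | OC[C@@H](CO[Si](C)(C)C(C)(C)C)CCO[Si](C)(C)C(C)(C)C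
F8 | step 10 | (R)-4-((tert-butyldimethylsilyl)oxy)-2-(((tert-butyldimethylsilyl)oxy)methyl)butanal | O=C[C@@H](CO[Si](C)(C)C(C)(C)C)CCO[Si](C)(C)C(C)(C)C
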